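Ring A (carotenoid numbering: C1 = CMe2, C3 = CH–O, C5/C6 = epoxide carbons) is cut across C1–C2 and C3–C4. C1, C6, C5, C4 and the three methyls are the silyl dienol ether of isopropenyl isopropyl ketone; C2–C3 is methyl vinyl ketone. One catalytic enantioselective [4+2] cycloaddition joins them, builds quaternary C1 and sets C3, exploiting the 1,4 relation between oxygen-bearing C3 and C6, which later carries the epoxide oxygen. Baeyer–Villiger oxidation turns acetyl into the C3–O bond, the enol ether becomes a triflate for C7 attachment, and Sharpless epoxidation sets C5/C6. C15 + C10 + C15 Wittig couplings and palmitoylation finish.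

Key step: step 3

Assumption: the (R)-oxazaborolidinium catalyst of the cycloaddition is taken to show the same sense of induction with the vinyl ketone as with acrylates (the mirror-image catalyst would be used otherwise), and (R)-α-ionone is taken as purchasable in high enantiomeric purity.

**Ring A: C15 epoxy aldehyde**

Step 1
Reactants: 1 N-methoxy-N-methylisobutyramide; 2 isopropenylmagnesium bromide
Product: 3 2,4-dimethylpent-1-en-3-one
Conditions: THF, 0 °C; cold 1 M HCl quench
Reagents that add atoms: none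
Why: Grignard acylation of an N-methoxy-N-methylamide: the chelated tetrahedral adduct survives until the acidic quench, so the enone should form without over-addition; no stereocenter is formed.

Step 2
Reactants: 3 2,4-dimethylpent-1-en-3-one
Product: 4 [(2,4-dimethylpenta-1,3-dien-3-yl)oxy]triisopropylsilane
Conditions: i-Pr3SiOTf, Et3N, CH2Cl2, 0 °C → rt
Reagents that add atoms: triisopropylsilyl trifluoromethanesulfonate, CC(C)[Si](C(C)C)(C(C)C)OS(=O)(=O)C(F)(F)F
Why: Silyl enol ether formation by soft enolisation: O-silylation followed by removal of the only α′-hydrogen (the isopropyl methine) by Et3N should give the cross-conjugated 2-silyloxy diene; no stereocenter is formed.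

Step 3
Reactants: 4 [(2,4-dimethylpenta-1,3-dien-3-yl)oxy]triisopropylsilane; 5 methyl vinyl ketone
Product: 6 1-[(1R)-3,5,5-trimethyl-4-(triisopropylsilyloxy)cyclohex-3-en-1-yl]ethan-1-one
Conditions: (R)-3,3-diphenyl-1-(o-tolyl)tetrahydro-1H,3H-pyrrolo[1,2-c][1,3,2]oxazaborole·HNTf2 (20 mol %, made from (R)-α,α-diphenylprolinol, tri(o-tolyl)boroxine and Tf2NH), CH2Cl2, −78 → −40 °C
Reagents that add atoms: none
Why: The protonated oxazaborolidine binds the enone oxygen, the enol-ether carbon C1 of 4 attacks the enone β-carbon (future C2) and the developing enolate carbon (future C3) closes onto C4 in a concerted but strongly asynchronous [4+2] cycloaddition, whose limiting form is a Mukaiyama–Michael addition followed by Michael ring closure. The closest known reaction type is the oxazaborolidinium-catalysed enantioselective Diels–Alder reaction of 2-silyloxy-1,3-dienes with enones and acrylates. The cyclohexene ring closes by the cycloaddition itself, that is by a 6-endo-trig attack of the enolate on the silyloxyallyl cation terminus if the second bond lags. The only new stereocenter, C3, is controlled by the catalyst, whose aryl group shields one face of the bound enone so that the diene should add to the open face and give (R)-6. The step needs para regioselectivity, secured by the silyloxy group on C6, which makes C1 and not C4 the nucleophilic terminus and so places the acetyl group 1,4 to that oxygen, and it needs ring closure to outrun silyl transfer to the enolate, which the bulky triisopropylsilyl group secures.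

Step 4
Reactants: 6 1-[(1R)-3,5,5-trimethyl-4-(triisopropylsilyloxy)cyclohex-3-en-1-yl]ethan-1-one
Product: 7 (4R)-4-acetyl-2,6,6-trimethylcyclohex-1-en-1-yl trifluoromethanesulfonate
Conditions: CsF, PhNTf2, 1,2-dimethoxyethane, rt
Reagents that add atoms: N-phenylbis(trifluoromethanesulfonimide), O=S(=O)(N(c1ccccc1)S(=O)(=O)C(F)(F)F)C(F)(F)F
Why: Enol triflate formation: fluoride cleaves the Si–O bond and the resulting tetrasubstituted cesium enolate, the only regioisomer possible because C1 is quaternary, is trapped on oxygen by PhNTf2; C3 is not touched.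

Step 5
Reactants: 7 (4R)-4-acetyl-2,6,6-trimethylcyclohex-1-en-1-yl trifluoromethanesulfonate
Product: 8 (4R)-4-acetoxy-2,6,6-trimethylcyclohex-1-en-1-yl trifluoromethanesulfonate
Conditions: mCPBA, NaHCO3, CH2Cl2, rt
Reagents that add atoms: 3-chloroperoxybenzoic acid, OOC(=O)c1cccc(Cl)c1
Why: Baeyer–Villiger oxidation: the secondary ring carbon C3 migrates in preference to methyl and with retention of configuration, while the tetrasubstituted alkene is deactivated towards epoxidation by the triflate group.

Step 6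
Reactants: 8 (4R)-4-acetoxy-2,6,6-trimethylcyclohex-1-en-1-yl trifluoromethanesulfonate; 9 (tributylstannyl)methanol
Product: 10 (1R)-4-(hydroxymethyl)-3,5,5-trimethylcyclohex-3-en-1-yl acetate
Conditions: Pd(PPh3)4, LiCl, 1,4-dioxane, 100 °C
Reagents that add atoms: none
Why: Stille cross-coupling: oxidative addition of the alkenyl triflate to zerovalent palladium (chloride-assisted) and hydroxymethyl transfer from tin should install C7 at the alcohol oxidation level without touching the acetate or C3.

Step 7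
Reactants: 10 (1R)-4-(hydroxymethyl)-3,5,5-trimethylcyclohex-3-en-1-yl acetate
Product: 11 (1R,3S,6R)-6-(hydroxymethyl)-1,5,5-trimethyl-7-oxabicyclo[4.1.0]heptan-3-yl acetate
Conditions: Ti(OiPr)4 (20 mol %), D-(−)-diethyl tartrate (25 mol %), t-BuOOH, 4 Å molecular sieves, CH2Cl2, −20 °C
Reagents that add atoms: tert-butyl hydroperoxide, CC(C)(C)OO
Why: Sharpless asymmetric epoxidation of a primary allylic alcohol: with D-(−)-diethyl tartrate the titanium-bound peroxide should be delivered to the face of C5=C6 opposite to the C3 acetoxy group, setting C5 and C6 under reagent control (anti epoxide).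

Step 8
Reactants: 11 (1R,3S,6R)-6-(hydroxymethyl)-1,5,5-trimethyl-7-oxabicyclo[4.1.0]heptan-3-yl acetate
Product: 12 (1R,3S,6S)-6-formyl-1,5,5-trimethyl-7-oxabicyclo[4.1.0]heptan-3-yl acetate
Conditions: Dess–Martin periodinane, NaHCO3, CH2Cl2, 0 °C → rt
Reagents that add atoms: none
Why: Dess–Martin oxidation of the primary alcohol under buffered, non-acidic conditions; the epoxy aldehyde has no α-hydrogen and cannot epimerise.

Step 9
Reactants: 12 (1R,3S,6S)-6-formyl-1,5,5-trimethyl-7-oxabicyclo[4.1.0]heptan-3-yl acetate; 13 diethyl [(2E)-3-cyano-2-methylprop-2-en-1-yl]phosphonate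
Product: 14 (2E,4E)-5-[(1S,4S,6R)-4-acetoxy-2,2,6-trimethyl-7-oxabicyclo[4.1.0]heptan-1-yl]-3-methylpenta-2,4-dienenitrile
Conditions: LiN(SiMe3)2, THF, −78 → 0 °C
Reagents that add atoms: none
Why: Horner–Wadsworth–Emmons olefination with a nitrile-stabilised allylic phosphonate anion: it should give the E C7=C8 bond, the 9E geometry coming from the equilibrating reagent (any 9Z isomer removed by chromatography); the ring stereocenters are untouched.

Step 10
Reactants: 14 (2E,4E)-5-[(1S,4S,6R)-4-acetoxy-2,2,6-trimethyl-7-oxabicyclo[4.1.0]heptan-1-yl]-3-methylpenta-2,4-dienenitrile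
Product: 15 (2E,4E)-5-[(1S,4S,6R)-4-hydroxy-2,2,6-trimethyl-7-oxabicyclo[4.1.0]heptan-1-yl]-3-methylpenta-2,4-dienal
Conditions: i-Bu2AlH, CH2Cl2, −78 °C; aq. potassium sodium tartrate, then wet SiO2
Reagents that add atoms: water, O
Why: Hydride reduction with i-Bu2AlH: the nitrile stops at the N-aluminated aldimine, hydrolysed to the aldehyde on work-up, and the acetate is cleaved to the C3 alcohol, while the epoxide is left alone at −78 °C.

**ε end: C15 hydroxy aldehyde**

Step 11
Reactants: 16 (R)-α-ionone; 17 diethyl (cyanomethyl)phosphonate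
Product: 18 (2E,4E)-3-methyl-5-[(1R)-2,6,6-trimethylcyclohex-2-en-1-yl]penta-2,4-dienenitrile
Conditions: NaH, THF, 0 °C → rt
Reagents that add atoms: none
Why: Horner–Wadsworth–Emmons olefination of the methyl ketone with the preformed phosphonate anion (no free base, so C6′ is not epimerised) should give mainly the 9′E nitrile, the minor 9′Z isomer being removed by chromatography.

Step 12
Reactants: 18 (2E,4E)-3-methyl-5-[(1R)-2,6,6-trimethylcyclohex-2-en-1-yl]penta-2,4-dienenitrile
Product: 19 (2E,4E)-3-methyl-5-[(1R)-2,6,6-trimethyl-4-oxocyclohex-2-en-1-yl]penta-2,4-dienenitrile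
Conditions: CrO3, 3,5-dimethylpyrazole, CH2Cl2, −20 °C
Reagents that add atoms: chromium trioxide CrO3, O=[Cr](=O)=O
Why: Allylic oxidation with the CrO3–3,5-dimethylpyrazole complex: the unhindered ring methylene C3′ next to the trisubstituted alkene is oxidised to the enone under non-basic conditions, so the γ-stereocenter C6′ should not epimerise.

Step 13
Reactants: 19 (2E,4E)-3-methyl-5-[(1R)-2,6,6-trimethyl-4-oxocyclohex-2-en-1-yl]penta-2,4-dienenitrile
Product: 20 (2E,4E)-5-[(1R,4R)-4-hydroxy-2,6,6-trimethylcyclohex-2-en-1-yl]-3-methylpenta-2,4-dienenitrile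
Conditions: (S)-1-methyl-3,3-diphenyltetrahydro-1H,3H-pyrrolo[1,2-c][1,3,2]oxazaborole (20 mol %), catecholborane, toluene, −78 °C
Reagents that add atoms: none
Why: Corey–Bakshi–Shibata reduction: the (S)-oxazaborolidine treats the alkenyl side of the enone as the large group and should deliver hydride to give the 3′R carbinol (trans to the C6′ chain) under reagent control, 1,2-selectively and without touching the nitrile.

Step 14
Reactants: 20 (2E,4E)-5-[(1R,4R)-4-hydroxy-2,6,6-trimethylcyclohex-2-en-1-yl]-3-methylpenta-2,4-dienenitrile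
Product: 21 (2E,4E)-5-[(1R,4R)-4-hydroxy-2,6,6-trimethylcyclohex-2-en-1-yl]-3-methylpenta-2,4-dienal
Conditions: i-Bu2AlH, CH2Cl2, −78 °C; aq. potassium sodium tartrate, then wet SiO2
Reagents that add atoms: water, O
Why: Hydride reduction of the nitrile with i-Bu2AlH to the N-aluminated aldimine and hydrolysis on work-up gives the dienal; the alkoxide formed from the free alcohol is inert and no stereocenter is touched.

**Central C10 unit**

Step 15
Reactants: 22 (2E,4E,6E)-2,7-dimethylocta-2,4,6-trienedial
Product: 23 (2E,4E,6E)-2,7-dimethylocta-2,4,6-triene-1,8-diol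
Conditions: NaBH4, MeOH/CH2Cl2, 0 °C
Reagents that add atoms: none
Why: Borohydride 1,2-reduction of both conjugated aldehydes; alkene geometry is retained and no stereocenter is formed.

Step 16
Reactants: 23 (2E,4E,6E)-2,7-dimethylocta-2,4,6-triene-1,8-diol
Product: 24 [(2E,4E,6E)-2,7-dimethylocta-2,4,6-triene-1,8-diyl]bis(triphenylphosphonium) dibromide
Conditions: PPh3·HBr (2.2 equiv), MeOH, rt
Reagents that add atoms: triphenylphosphine hydrobromide, [Br-].c1ccc(cc1)[PH+](c1ccccc1)c1ccccc1
Why: Phosphonium salt formation from an allylic alcohol (acid-promoted ionisation and capture by triphenylphosphine at the primary terminus, which keeps the triene conjugated); no stereocenter is formed.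

**Assembly**

Step 17
Reactants: 24 [(2E,4E,6E)-2,7-dimethylocta-2,4,6-triene-1,8-diyl]bis(triphenylphosphonium) dibromide (3 equiv); 21 (2E,4E)-5-[(1R,4R)-4-hydroxy-2,6,6-trimethylcyclohex-2-en-1-yl]-3-methylpenta-2,4-dienal
Product: 25 [(2E,4E,6E,8E,10E,12E)-13-[(1R,4R)-4-hydroxy-2,6,6-trimethylcyclohex-2-en-1-yl]-2,7,11-trimethyltrideca-2,4,6,8,10,12-hexaen-1-yl]triphenylphosphonium bromide
Conditions: NaOMe (1 equiv), MeOH/CH2Cl2, 0 °C → rt
Reagents that add atoms: none
Why: Wittig olefination: with the bis-salt in threefold excess and one equivalent of base mainly one terminus is converted to the ylide and condenses with the aldehyde, leaving the second phosphonium group for step 18; the new C11′=C12′ bond should be mainly E and any Z isomer is carried on to the thermal equilibration of step 18.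

Step 18
Reactants: 25 the C25 phosphonium bromide; 15 (2E,4E)-5-[(1S,4S,6R)-4-hydroxy-2,2,6-trimethyl-7-oxabicyclo[4.1.0]heptan-1-yl]-3-methylpenta-2,4-dienal
Product: 27 (3S,5R,6S,3′R,6′R)-5,6-epoxy-5,6-dihydro-β,ε-carotene-3,3′-diol (lutein 5,6-epoxide), via 11Z isomer of lutein 5,6-epoxide 26 (not isolated)
Conditions: NaOMe, MeOH/CH2Cl2, 0 °C → rt; then EtOAc, 60 °C, N2, dark
Reagents that add atoms: none
Why: Wittig olefination forming C11=C12 under protic, mildly basic conditions that spare the vinylogous epoxide and the free alcohols; the sterically hindered Z isomers about the new disubstituted bonds should relax to all-E on gentle warming, and no stereocenter is touched.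

Step 19
Reactants: 27 lutein 5,6-epoxide; 28 palmitoyl chloride (2.5 equiv)
Product: 29 (3S,5R,6S,3′R,6′R)-5,6-epoxy-5,6-dihydro-β,ε-carotene-3,3′-diyl dipalmitate (CNP0344034.1)
Conditions: pyridine, DMAP (cat.), CH2Cl2, 0 °C → rt
Reagents that add atoms: none
Why: Acylation (esterification) of both secondary alcohols with the acid chloride under pyridine/DMAP catalysis, which keeps the medium basic and so protects the acid-labile epoxide and the allylic C3′–O bond; configuration is retained since no C–O bond is broken.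

**Compound list**

1 | N-methoxy-N-methylisobutyramide | CC(C)C(=O)N(C)OC | starting material
2 | isopropenylmagnesium bromide (THF solution) | CC(=C)[Mg]Br | starting material
3 | 2,4-dimethylpent-1-en-3-one | CC(C)C(=O)C(C)=C | intermediate
4 | [(2,4-dimethylpenta-1,3-dien-3-yl)oxy]triisopropylsilane | CC(C)=C(O[Si](C(C)C)(C(C)C)C(C)C)C(C)=C | intermediate
5 | methyl vinyl ketone (but-3-en-2-one) | CC(=O)C=C | starting material
6 | 1-[(1R)-3,5,5-trimethyl-4-(triisopropylsilyloxy)cyclohex-3-en-1-yl]ethan-1-one | CC(=O)[C@H]1CC(C)(C)C(O[Si](C(C)C)(C(C)C)C(C)C)=C(C)C1 | intermediate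
7 | (4R)-4-acetyl-2,6,6-trimethylcyclohex-1-en-1-yl trifluoromethanesulfonate | CC(=O)[C@H]1CC(C)(C)C(OS(=O)(=O)C(F)(F)F)=C(C)C1 | intermediate
8 | (4R)-4-acetoxy-2,6,6-trimethylcyclohex-1-en-1-yl trifluoromethanesulfonate | CC(=O)O[C@H]1CC(C)(C)C(OS(=O)(=O)C(F)(F)F)=C(C)C1 | intermediate
9 | (tributylstannyl)methanol | CCCC[Sn](CCCC)(CCCC)CO | starting material
10 | (1R)-4-(hydroxymethyl)-3,5,5-trimethylcyclohex-3-en-1-yl acetate | CC(=O)O[C@H]1CC(C)(C)C(CO)=C(C)C1 | intermediate
11 | (1R,3S,6R)-6-(hydroxymethyl)-1,5,5-trimethyl-7-oxabicyclo[4.1.0]heptan-3-yl acetate (epoxide anti to acetoxy) | CC(=O)O[C@H]1CC(C)(C)[C@]2(CO)O[C@]2(C)C1 | intermediate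
12 | (1R,3S,6S)-6-formyl-1,5,5-trimethyl-7-oxabicyclo[4.1.0]heptan-3-yl acetate | CC(=O)O[C@H]1CC(C)(C)[C@]2(C=O)O[C@]2(C)C1 | intermediate
13 | diethyl [(2E)-3-cyano-2-methylprop-2-en-1-yl]phosphonate | CCOP(=O)(OCC)C/C(C)=C/C#N | starting material
14 | (2E,4E)-5-[(1S,4S,6R)-4-acetoxy-2,2,6-trimethyl-7-oxabicyclo[4.1.0]heptan-1-yl]-3-methylpenta-2,4-dienenitrile | CC(=O)O[C@H]1CC(C)(C)[C@]2(/C=C/C(C)=C/C#N)O[C@]2(C)C1 | intermediate
15 | (2E,4E)-5-[(1S,4S,6R)-4-hydroxy-2,2,6-trimethyl-7-oxabicyclo[4.1.0]heptan-1-yl]-3-methylpenta-2,4-dienal | O[C@H]1CC(C)(C)[C@]2(/C=C/C(C)=C/C=O)O[C@]2(C)C1 | intermediate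
16 | (R)-α-ionone, (3E)-4-[(1R)-2,6,6-trimethylcyclohex-2-en-1-yl]but-3-en-2-one | CC(=O)/C=C/[C@H]1C(C)=CCCC1(C)C | starting material
17 | diethyl (cyanomethyl)phosphonate | CCOP(=O)(OCC)CC#N | starting material
18 | (2E,4E)-3-methyl-5-[(1R)-2,6,6-trimethylcyclohex-2-en-1-yl]penta-2,4-dienenitrile | N#C/C=C(C)/C=C/[C@H]1C(C)=CCCC1(C)C | intermediate
19 | (2E,4E)-3-methyl-5-[(1R)-2,6,6-trimethyl-4-oxocyclohex-2-en-1-yl]penta-2,4-dienenitrile | N#C/C=C(C)/C=C/[C@H]1C(C)=CC(=O)CC1(C)C | intermediate
20 | (2E,4E)-5-[(1R,4R)-4-hydroxy-2,6,6-trimethylcyclohex-2-en-1-yl]-3-methylpenta-2,4-dienenitrile | N#C/C=C(C)/C=C/[C@H]1C(C)=C[C@H](O)CC1(C)C | intermediate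
21 | (2E,4E)-5-[(1R,4R)-4-hydroxy-2,6,6-trimethylcyclohex-2-en-1-yl]-3-methylpenta-2,4-dienal | O=C/C=C(C)/C=C/[C@H]1C(C)=C[C@H](O)CC1(C)C | intermediate
22 | (2E,4E,6E)-2,7-dimethylocta-2,4,6-trienedial | O=C/C(C)=C/C=C/C=C(C)/C=O | starting material
23 | (2E,4E,6E)-2,7-dimethylocta-2,4,6-triene-1,8-diol | OC/C(C)=C/C=C/C=C(C)/CO | intermediate
24 | [(2E,4E,6E)-2,7-dimethylocta-2,4,6-triene-1,8-diyl]bis(triphenylphosphonium) dibromide | [Br-].[Br-].c1ccccc1[P+](c1ccccc1)(c1ccccc1)C/C(C)=C/C=C/C=C(C)/C[P+](c1ccccc1)(c1ccccc1)c1ccccc1 | intermediate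
25 | [(2E,4E,6E,8E,10E,12E)-13-[(1R,4R)-4-hydroxy-2,6,6-trimethylcyclohex-2-en-1-yl]-2,7,11-trimethyltrideca-2,4,6,8,10,12-hexaen-1-yl]triphenylphosphonium bromide | [Br-].c1ccccc1[P+](c1ccccc1)(c1ccccc1)C/C(C)=C/C=C/C=C(C)/C=C/C=C(C)/C=C/[C@H]1C(C)=C[C@H](O)CC1(C)C | intermediate
26 | (11Z)-(3S,5R,6S,3′R,6′R)-5,6-epoxy-5,6-dihydro-β,ε-carotene-3,3′-diol | O[C@H]1CC(C)(C)[C@]2(\C=C\C(C)=C\C=C/C(C)=C/C=C/C=C(C)/C=C/C=C(C)/C=C/[C@H]3C(C)=C[C@H](O)CC3(C)C)O[C@]2(C)C1 | intermediate (not isolated)
27 | (all-E)-(3S,5R,6S,3′R,6′R)-5,6-epoxy-5,6-dihydro-β,ε-carotene-3,3′-diol (lutein 5,6-epoxide) | O[C@H]1CC(C)(C)[C@]2(/C=C/C(C)=C/C=C/C(C)=C/C=C/C=C(C)/C=C/C=C(C)/C=C/[C@H]3C(C)=C[C@H](O)CC3(C)C)O[C@]2(C)C1 | intermediate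
28 | palmitoyl chloride (hexadecanoyl chloride) | CCCCCCCCCCCCCCCC(=O)Cl | starting material
29 | (3S,5R,6S,3′R,6′R)-5,6-epoxy-5,6-dihydro-β,ε-carotene-3,3′-diyl dipalmitate | CCCCCCCCCCCCCCCC(=O)O[C@H]1CC(C)(C)[C@]2(/C=C/C(C)=C/C=C/C(C)=C/C=C/C=C(C)/C=C/C=C(C)/C=C/[C@H]3C(C)=C[C@H](OC(=O)CCCCCCCCCCCCCCC)CC3(C)C)O[C@]2(C)C1 | target

**Step count and risks**

Total step count: 19. Longest linear sequence: 12 steps (steps 1–10, 18 and 19).

The three steps most likely to fail:

Step 3. The cycloaddition may proceed with poor enantiofacial discrimination, because at this hindered diene the second bond (C3–C4) can lag so far behind the first that the catalyst no longer dictates which enolate face closes. Fallback: setting out from 4 and 5, the cycloaddition is run with Me2AlCl in CH2Cl2 at −78 °C to give the racemic cycloadduct F1. This is carried through the conditions of steps 4, 5 and 6 as the racemic triflate ketone F2, the racemic triflate acetate F3 and the racemic allylic alcohol F4. Absolute control is then transferred to the reagent-controlled epoxidation of step 7, in which D-(−)-diethyl tartrate should oxidise the same alkene face of both enantiomers. The (R)-half gives 11 and the (S)-half gives the syn-epoxide diastereomer F5, which is removed by chromatography; the route is rejoined at 11.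

Step 4. Proton transfer from the acetyl group to the cesium enolate may compete with O-sulfonylation, giving the wrong enol triflate and eroding the C3 stereocenter. Fallback: setting out from 6, the silyl enol ether is cleaved with HF·pyridine in MeCN to the diketone F6. The unhindered methyl ketone alone is converted into its dioxolane, the ketal ketone F7, with 1,2-bis(trimethylsilyloxy)ethane and catalytic Me3SiOTf at −78 °C; the ring ketone, flanked by C1 and C5, should not react. KN(SiMe3)2 and PhNTf2 then give the ketal triflate F8 from the only enolisable ring position, and pyridinium p-toluenesulfonate in wet acetone releases the methyl ketone, returning to the route at 7.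

Step 6. Transmetalation of the sp3 hydroxymethyl group to the hindered, tetrasubstituted alkenylpalladium may be too slow, so that butyl transfer or reduction of the triflate takes over. Fallback: setting out from 8, reductive carbonylation (Pd(PPh3)4, CO, Bu3SnH, THF, 50 °C) gives the enal F9, and Luche reduction (NaBH4, CeCl3, MeOH, −20 °C) reduces the aldehyde without touching the acetate, returning to the route at 10.

Further compounds
F1 | step 3 | racemic 1-[3,5,5-trimethyl-4-(triisopropylsilyloxy)cyclohex-3-en-1-yl]ethan-1-one | CC(=O)C1CC(C)(C)C(O[Si](C(C)C)(C(C)C)C(C)C)=C(C)C1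
F2 | step 3 | racemic 4-acetyl-2,6,6-trimethylcyclohex-1-en-1-yl trifluoromethanesulfonate | CC(=O)C1CC(C)(C)C(OS(=O)(=O)C(F)(F)F)=C(C)C1
F3 | step 3 | racemic 4-acetoxy-2,6,6-trimethylcyclohex-1-en-1-yl trifluoromethanesulfonate | CC(=O)OC1CC(C)(C)C(OS(=O)(=O)C(F)(F)F)=C(C)C1
F4 | step 3 | racemic 4-(hydroxymethyl)-3,5,5-trimethylcyclohex-3-en-1-yl acetate | CC(=O)OC1CC(C)(C)C(CO)=C(C)C1
F5 | step 3 | (1R,3R,6R)-6-(hydroxymethyl)-1,5,5-trimethyl-7-oxabicyclo[4.1.0]heptan-3-yl acetate (epoxide syn to acetoxy) | CC(=O)O[C@@H]1CC(C)(C)[C@]2(CO)O[C@]2(C)C1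
F6 | step 4 | (4R)-4-acetyl-2,2,6-trimethylcyclohexan-1-one (both C6 epimers) | CC(=O)[C@H]1CC(C)(C)C(=O)C(C)C1
F7 | step 4 | (4R)-2,2,6-trimethyl-4-(2-methyl-1,3-dioxolan-2-yl)cyclohexan-1-one (both C6 epimers) | CC1(OCCO1)[C@H]1CC(C)(C)C(=O)C(C)C1
F8 | step 4 | (4R)-2,6,6-trimethyl-4-(2-methyl-1,3-dioxolan-2-yl)cyclohex-1-en-1-yl trifluoromethanesulfonate | CC1(OCCO1)[C@H]1CC(C)(C)C(OS(=O)(=O)C(F)(F)F)=C(C)C1
F9 | step 6 | (1R)-4-formyl-3,5,5-trimethylcyclohex-3-en-1-yl acetate | CC(=O)O[C@H]1CC(C)(C)C(C=O)=C(C)C1
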